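(The data come from a simulation for substances that don't exist, noise included.)

Two numbers are asked of this flask, and they are nearly one, since maple's last reading puts monomer in chains and free monomer at 99.0% together.

| setting | maple | alder | cedar | flask |
|---|---|---|---|---|
| free monomer | 0.045 M | 0.045 M | 0.022 M | 0.045 M |
| initiator | 0.15 mM | 0.33 mM | 0.22 mM | 0.22 mM |
| remark | run made earlier | run made earlier | run made earlier |  |
| time |  |  |  | 40 min |

- maple (time / min: monomer in chains / %, free monomer / %): 4.00: 4, 95; 6.00: 6, 95; 10.0: 13, 90; 20.0: 29, 70; 30.0: 41, 60; 50.0: 45, 54
- alder (time / min: monomer in chains / %, free monomer / %): 8.00: 17, 81; 15.0: 36, 64; 25.0: 51, 45; 30.0: 56, 45; 40.0: 57, 41; 50.0: 60, 41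
- cedar (time / min: monomer in chains / %, free monomer / %): 4.00: 4, 99; 8.00: 7, 93; 15.0: 21, 79; 25.0: 37, 60; 50.0: 58, 40

(readings scatter by 1.5 percentage points)

* amount of monomer in chains in the flask at 40 min, in percent of the free monomer charged
* amount of free monomer in the flask at 40 min, in percent of the free monomer charged



Maple and alder both level off, and alder reads 41% free at 40.0 min and at 50.0 min, so I take a last reading as an estimate for 40 min. Write E = −ln(fraction of free monomer left): maple's last reading gives 0.616, alder's 0.892.

Bo holds that E goes with the initiator charge. Anchored on maple, the nearer run, this flask gets 0.904, or 40.5% free.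

Ines objects: from maple to alder the initiator grows by a factor of 2.20 but E by 1.45, a reading of order 0.469, so she takes the square root. She multiplies E by the root of 0.22 mM over the run's initiator. Maple then gives 0.746 and alder 0.728. Their mean is the stall index S, the stall exponent carried to this flask's charge at 0.045 M of free monomer: 0.737. That monomer level matters: cedar, with half of it at the same initiator, reads 0.916 at its last reading. My own reckoning follows her: 47.9% free and 52.1% in chains.

The forecast takes her side at 50% in chains and 50% free, holding that plateaus “scale as the square root of initiator”, which puts free monomer 2.1 percentage points above my reckoning.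

The flask gives 51.3% in chains and 48.3% free, an E of 0.728.

    free monomer + initiator → living end + monomer in chains (k = 0.0260 L mol⁻¹ s⁻¹)
    free monomer + living end → monomer in chains + living end, rate k2*[living end]*[free monomer] (k = 5.30 L mol⁻¹ s⁻¹)
    living end + monomer in chains → dead end (k = 0.0960 L mol⁻¹ s⁻¹)

With the step from living end + monomer in chains to dead end struck out, this flask stands at 81.2% in chains, not 51.3%: dying ends are the main reason for its stall. At a given level of living end, this flask's free monomer falls pseudo-first-order, so E adds up the work of the living ends over the time. Bo's proportion comes close early on: at 10.0 min this flask holds 0.0289% dead end, and maple's two readings at that time, averaged as monomer used and scaled his way, give 83.6% free against 83.1%. For a neighbour flask with 0.880 mM of initiator and the same 0.045 M of free monomer, S gives 22.9% free, and at 40 min that flask holds 21.9%.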